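## Retrosynthetic overview

1. Target acid ⇐ C1 primary alcohol ⇐ 1,2-dioxane closed last, by 6-exo capture of a C6 tertiary allylic cation by a C3 peroxide; the O–O unit enters by SN2 (inversion) at C3.
2. Acyclic 3,6-diol ⇐ γ-lactone 18 + alkenyllithium from vinyl iodide 8, then EtMgBr at C6.
3. Lactone 18 (C3, C4) ⇐ iodolactonisation of a γ,δ-unsaturated amide; C4 and the C4–C5 bond come from an Eschenmoser–Claisen [3,3] rearrangement with chirality transfer from (R)-but-3-yn-2-ol (key step).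
4. Vinyl iodide 8 (C10) ⇐ (S)-1,2-epoxybutane: acetylide opening, copper-catalysed SN2 butylation (inversion), carboalumination/iodination.
5. Ring order: a temporary γ-lactone (steps 9–11) relays C4 to C3; the only ring of the target, the 1,2-dioxane, is formed in step 15.

Assumption: (S)-1,2-epoxybutane and (R)-but-3-yn-2-ol are taken as inexpensive commercial chiral building blocks; atoms are numbered C1 (carboxyl) to C14 along the main chain throughout.

## Route

Step 1
Reactants: 1 (S)-2-ethyloxirane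
Product: 2 (S)-hex-5-yn-3-ol
Conditions: LiC≡CH·H2NCH2CH2NH2, DMSO, 0 °C → rt; then H2O
Reagents that add atoms: lithium acetylide–ethylenediamine complex, [Li]C#C.NCCN
Why: SN2 epoxide opening (acetylide alkylation) at the unsubstituted carbon leaves the purchased stereocentre untouched.

Step 2
Reactants: 2 (S)-hex-5-yn-3-ol
Product: 3 (S)-hex-5-yn-3-yl 4-methylbenzenesulfonate
Conditions: TsCl, pyridine, DMAP (cat.), CH2Cl2, 0 °C → rt
Reagents that add atoms: 4-methylbenzenesulfonyl chloride, Cc1ccc(cc1)S(Cl)(=O)=O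
Why: Tosylation of the secondary alcohol proceeds with retention and creates the leaving group.

Step 3
Reactants: 3 (S)-hex-5-yn-3-yl 4-methylbenzenesulfonate
Product: 6 (S)-4-ethyloct-1-yne, via alkynylmagnesium chloride of the tosylate 4 (not isolated), via alkynylmagnesium chloride of the coupled product 5 (not isolated)
Conditions: n-BuMgCl (2.3 equiv), CuI (10 mol%), TMEDA, LiOMe, THF, 0 °C; then H2O
Reagents that add atoms: butylmagnesium chloride, CCCC[Mg]Cl
Why: Copper-catalysed Kumada-type SN2 alkyl–alkyl coupling of the secondary tosylate goes with inversion, turning the epoxide-derived centre into the (S) ethyl/butyl stereocentre C10; the first equivalent of Grignard only deprotonates the alkyne.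

Step 4
Reactants: 6 (S)-4-ethyloct-1-yne
Product: 8 (1E,4S)-4-ethyl-1-iodo-2-methyloct-1-ene, via alkenyldimethylalane 7 (not isolated)
Conditions: AlMe3 (2 equiv), Cp2ZrCl2 (20 mol%), CH2Cl2, 0 °C → rt; then I2, THF, −30 → 0 °C
Reagents that add atoms: trimethylaluminium, C[Al](C)C; iodine, I-I
Why: Negishi zirconium-catalysed carboalumination adds Me–Al syn across the terminal alkyne and iodinolysis occurs with retention, fixing the E trisubstituted alkene.

Step 5
Reactants: 9 (R)-but-3-yn-2-ol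
Product: 11 (R)-hex-3-yn-2-ol, via dilithium alkoxide acetylide 10 (not isolated)
Conditions: n-BuLi (2.2 equiv), THF/DMPU, −78 → −20 °C; EtI, → rt; then H2O
Reagents that add atoms: iodoethane, CCI
Why: C-alkylation of the alkoxide/acetylide dianion (acetylide alkylation) extends the alkyne without touching the carbinol centre.

Step 6
Reactants: 11 (R)-hex-3-yn-2-ol
Product: 12 (2R,3E)-hex-3-en-2-ol
Conditions: NaAlH2(OCH2CH2OCH3)2, THF, 0 °C → rt; then H2O
Reagents that add atoms: none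
Why: Alkoxide-directed trans-hydroalumination of the propargylic alcohol gives the E allylic alcohol only.

Step 7
Reactants: 12 (2R,3E)-hex-3-en-2-ol
Product: 14 (3R,4E)-3-ethyl-N,N-dimethylhex-4-enamide, via ketene N,O-acetal 13 (not isolated)
Conditions: CH3C(OCH3)2N(CH3)2, xylenes, 140 °C
Reagents that add atoms: 1,1-dimethoxy-N,N-dimethylethanamine, COC(C)(OC)N(C)C
Why: Eschenmoser–Claisen [3,3]-sigmatropic rearrangement through a chair with the carbinol methyl equatorial forms the C4–C5 bond suprafacially, transferring the (R) carbinol chirality to (R)-C4 and giving the E alkene.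

Step 8
Reactants: 14 (3R,4E)-3-ethyl-N,N-dimethylhex-4-enamide
Product: 15 (3R,4E)-6-[(tert-butyldiphenylsilyl)oxy]-3-ethyl-N,N-dimethylhex-4-enamide
Conditions: CH2=CHCH2OSi(t-Bu)Ph2 (3 equiv), second-generation Grubbs catalyst RuCl2(=CHPh)(PCy3)(H2IMes) (3 mol%), CH2Cl2, 40 °C
Reagents that add atoms: (allyloxy)(tert-butyl)diphenylsilane, C=CCO[Si](c1ccccc1)(c1ccccc1)C(C)(C)C
Why: Olefin cross-metathesis swaps the propenyl methyl for the silyloxymethyl terminus (C1, C2) with loss of propene; C4 is untouched and the E/Z ratio is irrelevant after step 10.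

Step 9
Reactants: 15 (3R,4E)-6-[(tert-butyldiphenylsilyl)oxy]-3-ethyl-N,N-dimethylhex-4-enamide
Product: 17 (4R,5R)-5-{(1S)-2-[(tert-butyldiphenylsilyl)oxy]-1-iodoethyl}-4-ethyloxolan-2-one, via iminium lactone iodide 16 (not isolated)
Conditions: I2 (3 equiv), THF/H2O (1:1), rt, dark
Reagents that add atoms: iodine, I-I; water, O
Why: Iodolactonisation of the γ,δ-unsaturated amide (5-exo, anti addition) puts the new C3–O bond trans to the C4 ethyl group through the allylic-strain-minimised transition state, and hydrolysis of the iminium gives the trans γ-lactone.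

Step 10
Reactants: 17 (4R,5R)-5-{(1S)-2-[(tert-butyldiphenylsilyl)oxy]-1-iodoethyl}-4-ethyloxolan-2-one
Product: 18 (4R,5S)-5-{2-[(tert-butyldiphenylsilyl)oxy]ethyl}-4-ethyloxolan-2-one
Conditions: n-Bu3SnH, AIBN (cat.), toluene, 80 °C
Reagents that add atoms: none
Why: Radical deiodination (tin hydride reduction) removes the C2 iodine without touching C3 or C4; any minor cis lactone is removed here by chromatography.

Step 11
Reactants: 8 (1E,4S)-4-ethyl-1-iodo-2-methyloct-1-ene; 18 (4R,5S)-5-{2-[(tert-butyldiphenylsilyl)oxy]ethyl}-4-ethyloxolan-2-one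
Product: 20 (3S,4R,7E,10S)-1-[(tert-butyldiphenylsilyl)oxy]-4,10-diethyl-3-hydroxy-8-methyltetradec-7-en-6-one, via alkenyllithium 19 (not isolated)
Conditions: 8, t-BuLi (2.1 equiv), Et2O, −78 °C; then 18, −78 °C; then H2O
Reagents that add atoms: none
Why: Iodine–lithium exchange with retention of alkene geometry and acyl substitution on the γ-lactone, which stops at the lithium lactolate at −78 °C, joins the fragments as the γ-hydroxy enone (in equilibrium with its lactol).

Step 12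
Reactants: 20 (3S,4R,7E,10S)-1-[(tert-butyldiphenylsilyl)oxy]-4,10-diethyl-3-hydroxy-8-methyltetradec-7-en-6-one
Product: 21 (3S,4R,6RS,7E,10S)-1-[(tert-butyldiphenylsilyl)oxy]-4,6,10-triethyl-8-methyltetradec-7-ene-3,6-diol
Conditions: EtMgBr (3 equiv), CeCl3, THF, −78 → 0 °C; then H2O
Reagents that add atoms: ethylmagnesium bromide, CC[Mg]Br
Why: Organocerium 1,2-addition to the enone gives the tertiary allylic alcohol as a mixture of C6 epimers, which does not matter because this centre is ionised in step 15.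

Step 13
Reactants: 21 (3S,4R,6RS,7E,10S)-1-[(tert-butyldiphenylsilyl)oxy]-4,6,10-triethyl-8-methyltetradec-7-ene-3,6-diol
Product: 22 (3S,4R,6RS,7E,10S)-1-[(tert-butyldiphenylsilyl)oxy]-4,6,10-triethyl-6-hydroxy-8-methyltetradec-7-en-3-yl 4-bromobenzenesulfonate
Conditions: 4-BrC6H4SO2Cl, pyridine, DMAP (cat.), CH2Cl2, 0 °C
Reagents that add atoms: 4-bromobenzenesulfonyl chloride, O=S(=O)(Cl)c1ccc(Br)cc1
Why: Selective sulfonylation of the secondary hydroxyl beside the hindered tertiary one activates C3 with retention; the product is used at once.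

Step 14
Reactants: 22 (3S,4R,6RS,7E,10S)-1-[(tert-butyldiphenylsilyl)oxy]-4,6,10-triethyl-6-hydroxy-8-methyltetradec-7-en-3-yl 4-bromobenzenesulfonate
Product: 23 (3R,4R,6RS,7E,10S)-1-[(tert-butyldiphenylsilyl)oxy]-4,6,10-triethyl-3-[(2-methoxypropan-2-yl)peroxy]-8-methyltetradec-7-en-6-ol
Conditions: CH3OC(CH3)2OOH, CsOH·H2O, DMF, 0 °C → rt
Reagents that add atoms: 2-hydroperoxy-2-methoxypropane, COC(C)(C)OO
Why: SN2 displacement of the brosylate by the caesium peroxide (Dussault perketal method) installs the O–O unit with inversion, (3S) to (3R); the peroxide anion is too weak a base to deprotonate the tertiary alcohol.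

Step 15
Reactants: 23 (3R,4R,6RS,7E,10S)-1-[(tert-butyldiphenylsilyl)oxy]-4,6,10-triethyl-3-[(2-methoxypropan-2-yl)peroxy]-8-methyltetradec-7-en-6-ol
Product: 25 tert-butyl{2-[(3R,4R,6R)-4,6-diethyl-6-[(1E,4S)-4-ethyl-2-methyloct-1-en-1-yl]-1,2-dioxan-3-yl]ethoxy}diphenylsilane, via tertiary allylic cation 24 (not isolated)
Conditions: TsOH·H2O (10 mol%), CH2Cl2, 0 °C
Reagents that add atoms: none
Why: Acid ionises the tertiary allylic alcohol and the E allyl cation is captured 6-exo by the tethered peroxide oxygen (SN1 etherification, the perketal leaving as acetone and methanol); a chair with the C4 ethyl and the alkenyl arm equatorial and the C3 arm and C6 ethyl axial is expected to favour (6R), but this selectivity is a qualitative prediction, and ring closure should outrun C7–C8 rotation so the E alkene is kept.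

Step 16
Reactants: 25 tert-butyl{2-[(3R,4R,6R)-4,6-diethyl-6-[(1E,4S)-4-ethyl-2-methyloct-1-en-1-yl]-1,2-dioxan-3-yl]ethoxy}diphenylsilane
Product: 26 2-[(3R,4R,6R)-4,6-diethyl-6-[(1E,4S)-4-ethyl-2-methyloct-1-en-1-yl]-1,2-dioxan-3-yl]ethan-1-ol
Conditions: n-Bu4NF, AcOH, THF, 0 °C → rt
Reagents that add atoms: none
Why: Fluoride desilylation buffered with acetic acid frees the primary alcohol without base-induced peroxide cleavage.

Step 17
Reactants: 26 2-[(3R,4R,6R)-4,6-diethyl-6-[(1E,4S)-4-ethyl-2-methyloct-1-en-1-yl]-1,2-dioxan-3-yl]ethan-1-ol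
Product: 28 2-[(3R,4R,6R)-4,6-diethyl-6-[(1E,4S)-4-ethyl-2-methyloct-1-en-1-yl]-1,2-dioxan-3-yl]acetic acid, via aldehyde 27 (not isolated)
Conditions: TEMPO (20 mol%), PhI(OAc)2 (2.5 equiv), MeCN/H2O, rt
Reagents that add atoms: water, O
Why: TEMPO/PhI(OAc)2 oxoammonium oxidation takes the primary alcohol through the aldehyde hydrate to the acid under conditions that spare the peroxide and the alkene.

## Compound list

1 | (S)-2-ethyloxirane | CC[C@H]1CO1 | starting material
2 | (S)-hex-5-yn-3-ol | CC[C@H](O)CC#C | intermediate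
3 | (S)-hex-5-yn-3-yl 4-methylbenzenesulfonate | CC[C@H](OS(=O)(=O)c1ccc(C)cc1)CC#C | intermediate
4 | [(4S)-4-(tosyloxy)hex-1-yn-1-yl]magnesium chloride | CC[C@H](OS(=O)(=O)c1ccc(C)cc1)CC#C[Mg]Cl | intermediate
5 | [(4S)-4-ethyloct-1-yn-1-yl]magnesium chloride | CCCC[C@H](CC)CC#C[Mg]Cl | intermediate
6 | (S)-4-ethyloct-1-yne | CCCC[C@H](CC)CC#C | intermediate
7 | [(1E,4S)-4-ethyl-2-methyloct-1-en-1-yl]dimethylalumane | CCCC[C@H](CC)C/C(C)=C/[Al](C)C | intermediate
8 | (1E,4S)-4-ethyl-1-iodo-2-methyloct-1-ene | CCCC[C@H](CC)C/C(C)=C/I | intermediate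
9 | (R)-but-3-yn-2-ol | C[C@@H](O)C#C | starting material
10 | dilithium salt of (R)-but-3-yn-2-ol (O-lithio, C4-lithio) | C[C@@H](O[Li])C#C[Li] | intermediate
11 | (R)-hex-3-yn-2-ol | C[C@@H](O)C#CCC | intermediate
12 | (2R,3E)-hex-3-en-2-ol | C[C@@H](O)/C=C/CC | intermediate
13 | 1-{[(2R,3E)-hex-3-en-2-yl]oxy}-N,N-dimethylethen-1-amine | C=C(N(C)C)O[C@H](C)/C=C/CC | intermediate
14 | (3R,4E)-3-ethyl-N,N-dimethylhex-4-enamide | C/C=C/[C@H](CC)CC(=O)N(C)C | intermediate
15 | (3R,4E)-6-[(tert-butyldiphenylsilyl)oxy]-3-ethyl-N,N-dimethylhex-4-enamide | CC(C)(C)[Si](OC/C=C/[C@H](CC)CC(=O)N(C)C)(c1ccccc1)c1ccccc1 | intermediate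
16 | N-[(4R,5R)-5-{(1S)-2-[(tert-butyldiphenylsilyl)oxy]-1-iodoethyl}-4-ethyloxolan-2-ylidene]-N-methylmethanaminium iodide | C[N+](C)=C1C[C@@H](CC)[C@H]([C@@H](I)CO[Si](c2ccccc2)(c2ccccc2)C(C)(C)C)O1.[I-] | intermediate
17 | (4R,5R)-5-{(1S)-2-[(tert-butyldiphenylsilyl)oxy]-1-iodoethyl}-4-ethyloxolan-2-one | O=C1C[C@@H](CC)[C@H]([C@@H](I)CO[Si](c2ccccc2)(c2ccccc2)C(C)(C)C)O1 | intermediate
18 | (4R,5S)-5-{2-[(tert-butyldiphenylsilyl)oxy]ethyl}-4-ethyloxolan-2-one (trans) | O=C1C[C@@H](CC)[C@H](CCO[Si](c2ccccc2)(c2ccccc2)C(C)(C)C)O1 | intermediate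
19 | [(1E,4S)-4-ethyl-2-methyloct-1-en-1-yl]lithium | CCCC[C@H](CC)C/C(C)=C/[Li] | intermediate
20 | (3S,4R,7E,10S)-1-[(tert-butyldiphenylsilyl)oxy]-4,10-diethyl-3-hydroxy-8-methyltetradec-7-en-6-one | CCCC[C@H](CC)C/C(C)=C/C(=O)C[C@@H](CC)[C@@H](O)CCO[Si](c1ccccc1)(c1ccccc1)C(C)(C)C | intermediate
21 | (3S,4R,6RS,7E,10S)-1-[(tert-butyldiphenylsilyl)oxy]-4,6,10-triethyl-8-methyltetradec-7-ene-3,6-diol (C6 epimers) | CCCC[C@H](CC)C/C(C)=C/C(O)(CC)C[C@@H](CC)[C@@H](O)CCO[Si](c1ccccc1)(c1ccccc1)C(C)(C)C | intermediate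
22 | (3S,4R,6RS,7E,10S)-1-[(tert-butyldiphenylsilyl)oxy]-4,6,10-triethyl-6-hydroxy-8-methyltetradec-7-en-3-yl 4-bromobenzenesulfonate (C6 epimers) | CCCC[C@H](CC)C/C(C)=C/C(O)(CC)C[C@@H](CC)[C@@H](OS(=O)(=O)c1ccc(Br)cc1)CCO[Si](c1ccccc1)(c1ccccc1)C(C)(C)C | intermediate
23 | (3R,4R,6RS,7E,10S)-1-[(tert-butyldiphenylsilyl)oxy]-4,6,10-triethyl-3-[(2-methoxypropan-2-yl)peroxy]-8-methyltetradec-7-en-6-ol (C6 epimers) | CCCC[C@H](CC)C/C(C)=C/C(O)(CC)C[C@@H](CC)[C@H](OOC(C)(C)OC)CCO[Si](c1ccccc1)(c1ccccc1)C(C)(C)C | intermediate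
24 | C6 tertiary allylic cation formed from 23 by loss of hydroxide (E at C7–C8) | CCCC[C@H](CC)C/C(C)=C/[C+](CC)C[C@@H](CC)[C@H](OOC(C)(C)OC)CCO[Si](c1ccccc1)(c1ccccc1)C(C)(C)C | intermediate
25 | tert-butyl{2-[(3R,4R,6R)-4,6-diethyl-6-[(1E,4S)-4-ethyl-2-methyloct-1-en-1-yl]-1,2-dioxan-3-yl]ethoxy}diphenylsilane | CCCC[C@H](CC)C/C(C)=C/[C@@]1(CC)C[C@@H](CC)[C@@H](CCO[Si](c2ccccc2)(c2ccccc2)C(C)(C)C)OO1 | intermediate
26 | 2-[(3R,4R,6R)-4,6-diethyl-6-[(1E,4S)-4-ethyl-2-methyloct-1-en-1-yl]-1,2-dioxan-3-yl]ethan-1-ol | CCCC[C@H](CC)C/C(C)=C/[C@@]1(CC)C[C@@H](CC)[C@@H](CCO)OO1 | intermediate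
27 | 2-[(3R,4R,6R)-4,6-diethyl-6-[(1E,4S)-4-ethyl-2-methyloct-1-en-1-yl]-1,2-dioxan-3-yl]acetaldehyde | CCCC[C@H](CC)C/C(C)=C/[C@@]1(CC)C[C@@H](CC)[C@@H](CC=O)OO1 | intermediate
28 | 2-[(3R,4R,6R)-4,6-diethyl-6-[(1E,4S)-4-ethyl-2-methyloct-1-en-1-yl]-1,2-dioxan-3-yl]acetic acid | CCCC[C@H](CC)C/C(C)=C/[C@@]1(CC)C[C@@H](CC)[C@@H](CC(=O)O)OO1 | target

## Step count and risks

Total step count: 17. Longest linear sequence: 13 steps (steps 5–17, from 9); the side-chain branch (steps 1–4) joins at step 11.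

Steps most likely to fail:

Step 15 (acid-triggered ring closure). The C6 selectivity rests on a qualitative chair argument and could be low; E/Z erosion of the allyl cation and elimination to dienes are also possible. Fallback: set out from brosylate 22 and reverse the order of C–O bond formation. Perhydrolysis of the tertiary allylic alcohol with the urea–H2O2 adduct and catalytic TsOH in Et2O at −20 °C gives (3S,4R,6RS,7E,10S)-1-[(tert-butyldiphenylsilyl)oxy]-4,6,10-triethyl-6-hydroperoxy-8-methyltetradec-7-en-3-yl 4-bromobenzenesulfonate F1. Cs2CO3 in DMF then closes the ring by intramolecular 6-exo-tet SN2 at C3 with inversion and returns to the route at 25. The C6 epimers and any C8 regioisomer formed in the perhydrolysis are separated at that stage.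

Step 14 (SN2 at a β-branched secondary brosylate). E2 elimination or tetrahydrofuran formation by the tertiary hydroxyl may win over substitution. Fallback: from 22, use superoxide as the oxygen nucleophile. KO2 with 18-crown-6 in DMSO/DMF at 0 °C displaces the brosylate with inversion and gives, after mildly acidic work-up, the free secondary hydroperoxide (3R,4R,6RS,7E,10S)-1-[(tert-butyldiphenylsilyl)oxy]-4,6,10-triethyl-3-hydroperoxy-8-methyltetradec-7-en-6-ol F2. This cyclises under the TsOH conditions of step 15 and rejoins the route at 25.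

Step 11 (mono-addition of the alkenyllithium to the lactone). Over-addition to the liberated enone or enolisation of the lactone may lower the yield. Fallback: from lactone 18, go through a Weinreb amide. Me(MeO)NH·HCl with AlMe3 opens 18 to (3R,4S)-6-[(tert-butyldiphenylsilyl)oxy]-3-ethyl-4-hydroxy-N-methoxy-N-methylhexanamide F3. TESOTf with 2,6-lutidine gives its 4-O-triethylsilyl ether F4. Alkenyllithium 19 (generated from 8 as in step 11) adds once to give (3S,4R,7E,10S)-1-[(tert-butyldiphenylsilyl)oxy]-4,10-diethyl-8-methyl-3-[(triethylsilyl)oxy]tetradec-7-en-6-one F5. HF·pyridine in THF removes the triethylsilyl group selectively and returns to the route at 20.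

Further compounds

F1 | step 15 | (3S,4R,6RS,7E,10S)-1-[(tert-butyldiphenylsilyl)oxy]-4,6,10-triethyl-6-hydroperoxy-8-methyltetradec-7-en-3-yl 4-bromobenzenesulfonate | CCCC[C@H](CC)C/C(C)=C/C(OO)(CC)C[C@@H](CC)[C@@H](OS(=O)(=O)c1ccc(Br)cc1)CCO[Si](c1ccccc1)(c1ccccc1)C(C)(C)C
F2 | step 14 | (3R,4R,6RS,7E,10S)-1-[(tert-butyldiphenylsilyl)oxy]-4,6,10-triethyl-3-hydroperoxy-8-methyltetradec-7-en-6-ol | CCCC[C@H](CC)C/C(C)=C/C(O)(CC)C[C@@H](CC)[C@H](OO)CCO[Si](c1ccccc1)(c1ccccc1)C(C)(C)C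
F3 | step 11 | (3R,4S)-6-[(tert-butyldiphenylsilyl)oxy]-3-ethyl-4-hydroxy-N-methoxy-N-methylhexanamide | CON(C)C(=O)C[C@@H](CC)[C@@H](O)CCO[Si](c1ccccc1)(c1ccccc1)C(C)(C)C
F4 | step 11 | (3R,4S)-6-[(tert-butyldiphenylsilyl)oxy]-3-ethyl-N-methoxy-N-methyl-4-[(triethylsilyl)oxy]hexanamide | CON(C)C(=O)C[C@@H](CC)[C@@H](O[Si](CC)(CC)CC)CCO[Si](c1ccccc1)(c1ccccc1)C(C)(C)C
F5 | step 11 | (3S,4R,7E,10S)-1-[(tert-butyldiphenylsilyl)oxy]-4,10-diethyl-8-methyl-3-[(triethylsilyl)oxy]tetradec-7-en-6-one | CCCC[C@H](CC)C/C(C)=C/C(=O)C[C@@H](CC)[C@@H](O[Si](CC)(CC)CC)CCO[Si](c1ccccc1)(c1ccccc1)C(C)(C)C
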